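## The problem

The target, 6-hydroxy-8-(2-hydroxy-4-methoxy-6-pentylphenoxy)-3-pentylisocoumarin (23), has no stereocentre, so the whole difficulty lies in connectivity and in telling four phenolic oxygens apart. Ring A is a phloroglucinol-type benzene fused to an enol lactone with a pentyl chain at C3. Ring B is an olivetol-type arene with a third oxygen at C1', between the pentyl group at C6' and the hydroxyl at C2'. The two halves meet in the diaryl ether O8–C1', which has three ortho substituents (C8a with the lactone carbonyl on one side, O2' and the pentyl chain on the other) and therefore needs electronically matched partners. O6 and O2' must end free, O4' methylated and O8 arylated, so the pairs O6/O8 and O2'/O4' have to be differentiated by the substrate and not by statistics. The enol lactone opens with hydroxide or alkoxide and its C3–C4 double bond can be hydrogenated; ring B is easily oxidised or C-alkylated; and the aryl methyl ether must survive the last deprotection. The feature that makes the key step possible is that C4a and C8a are neighbouring carbons of ring A which carry C4 and the carbonyl carbon C1, with C8a next to the C8 oxygen. An aryne across C4a–C8a is polarised by that oxygen so that a carbon nucleophile goes to C4a and CO2 to C8a, and because O6 and O8 are meta to each other the aryne can come from a symmetrical 3,5-dioxygenated phenol.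

## Retrosynthesis

**Unmasking.** Target 23 is traced back to the bis(benzyl ether) 22; no skeletal bond is cut. Benzyl is chosen for O6 and O2' because it tolerates organolithium at low temperature, fluoride, palladium and mild base. It can be removed by a Lewis acid that leaves the methyl ether, the lactone and the C3–C4 double bond alone. The forward step must cleave two aryl benzyl ethers without C-benzylating ring B.

**Diaryl ether.** In 22 the bond between C8 and the ether oxygen is cut, giving the 8-triflate 14 and the ring B phenol 21. The neighbouring cut, O–C1', would pair the chelated, electron-poor 8-hydroxyl of 13 with an electron-rich, doubly ortho-substituted aryl metal, which is mismatched for both copper and palladium chemistry. The chosen cut pairs an electron-poor aryl electrophile, activated by the peri carbonyl, with an electron-rich phenoxide. The two halves are of similar size, so the route becomes convergent. The forward reaction must accept a 2,6-disubstituted phenol and use a base mild enough for the lactone.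

**Differentiating O6 and O8.** Triflate 14 comes from the chelated phenol 13, and 13 from the symmetrically protected isocoumarin 12 by removing only the benzyl group peri to the carbonyl. No skeletal bond is cut. The lactone carbonyl itself distinguishes the two oxygens, so 12 can carry two identical ethers and its precursor can be symmetrical.

**Isocoumarin (key disconnection).** In 12 the bonds C4a–C4, C8a–C1 and O2–C3 are cut together, leading to the silyl triflate 7, 1-heptyne (8) and carbon dioxide (9). Compared with lateral metalation and acylation of an orsellinate, or Sonogashira coupling and cyclisation of a tetrasubstituted ortho-halobenzoate, this removes the lactone ring and both carbon substituents of ring A in one catalytic step and needs no strong base. The precursors are a symmetrical arene, a seven-carbon alkyne and a gas. The forward reaction needs regioselective addition of the acetylide to the aryne, CO2 capture before protonation and 6-endo ring closure.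

**Aryne precursor.** Silyl triflate 7 is traced through the ortho-silyl carbamate 5 and carbamate 2 to 3,5-bis(benzyloxy)phenol (1); the only bond cut is C2–Si. Because 1 is symmetrical, both positions ortho to the phenol oxygen are equivalent and only one silyl triflate can form. The forward sequence is carbamate-directed ortho-metalation, silylation, and exchange of carbamate for triflate.

**Ring B.** Phenol 21 is traced to aldehyde 19 by replacing the C1'–O bond with a C1'–CHO bond (Dakin-type oxidation in the forward sense). Aldehyde 19 goes back through 18 and 17 to olivetol (15). The formyl group serves twice: it enters at the carbon between a hydroxyl and the pentyl chain, its hydrogen bond makes O2' and O4' chemically different so that methyl and benzyl can be placed in turn, and it is finally converted into the phenol oxygen.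

## Roads not taken

**Alternative 1:** Ring A is cut across C4a–C5 and C6–C7, so that C5 and C6 come from an alkyne and the other four ring carbons from a 2-pyrone.
- Forward step: the pyrone ester A2, carrying ring B as a 4-aryloxy group, and the silyl ynol ether A3 undergo an inverse-demand Diels–Alder addition; decarboxylative cycloreversion gives benzoate A1.
- Merits: the ether oxygen is attached by addition–elimination of phenol 21 at a vinylogous ester carbon, which avoids any hindered aryl coupling and is better than the chosen plan on that point. O6 and O8 are different from the start.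
- Weak points: the 4-aryloxy donor makes the pyrone a poorer acceptor and the 6-methyl group hinders the terminus that the nucleophilic alkyne carbon must attack. Heating is therefore expected, and silyl ynol ethers rearrange to silylketenes under such conditions. A1 is still only a toluate, so the lactone needs lateral deprotonation, acylation with a hexanoyl electrophile and cyclisation, followed by two different deprotections.
- Comparison: the step count is similar. The chosen plan sets against the easier ether bond a polarity-matched palladium coupling and a catalytic step with close precedent that closes the lactone directly, without a late strongly basic step.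

**Alternative 2:** Ring B itself is cut across C1'–C6' and C2'–C3'.
- Forward step: an alkoxide base adds the aryloxymalonate A5 to enone A6 (Michael addition) and the methyl ketone enolate then closes onto a malonate ester (Claisen), giving the cyclohexane-1,3-dione A4.
- Merits: the O–C1' bond is made by alkylating a ring A phenol at an sp3 malonate carbon, the easiest way to form this hindered ether. No olivetol and no coupling catalyst are needed; in this respect it is better than the chosen plan.
- Weak points: the malonate carbon is tertiary and bears an aryloxy group, so the conjugate addition builds a quaternary centre next to the pentyl-bearing carbon and is reversible. A4 still needs dealkoxycarbonylation, dehydrogenation to the arene and selective methylation of one of two new hydroxyls. The lactone must then be built from the toluamide by lateral metalation in the presence of the finished ring B.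
- Comparison: this is the longest road. The chosen plan buys the ring B oxygen pattern with olivetol, differentiates it by high-precedent steps without redox adjustments, and is roughly half as long in its linear sequence.

**Alternative 3:** Ring A is cut across C4a–C8a, C6–C7, C8–C8a and C5–C6 (Danheiser benzannulation).
- Forward step: irradiation of the diazo keto ester A8 triggers a Wolff shift to a vinylketene, which adds [2+2] to the aryl ethynyl ether A9. Four-electron ring opening and six-electron electrocyclisation on heating give phenol A7.
- Merits: ring A is formed fully substituted, with O6 free and O8 already arylated. The ether oxygen arrives with an ynol ether made from 21, so no aryl coupling is needed. Regiochemistry follows from ketene polarity.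
- Weak points: the ketene bears an ester and is also an acylketene, which can react with the electron-rich alkyne as a heterodiene. Doubly ortho-substituted aryl ynol ethers are less studied and thermally fragile partners, and the photochemical step limits scale. As in alternative 1, the product is a toluate whose phenol must be protected before the lactone is built by lateral metalation.
- Comparison: differentiation of O6 and O8 is built in and more elegant here. The chosen plan answers with a one-step chelation-controlled differentiation and direct formation of the lactone ring.

Key step: step 4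

## Route

Remark: 3,5-bis(benzyloxy)phenol (1), 1-heptyne (8), olivetol (15) and chloro[1,3-bis(2,6-diisopropylphenyl)imidazol-2-ylidene]copper (IPrCuCl) are taken as purchasable. The target has no stereocentre, so no step has to set configuration.

Step 1
Reactants: 1 3,5-bis(benzyloxy)phenol
Product: 2 3,5-bis(benzyloxy)phenyl N-isopropylcarbamate
Conditions: i-PrNCO, Et3N (cat.), CH2Cl2, rt
Reagents that add atoms: isopropyl isocyanate, CC(C)N=C=O
Why: Base-catalysed addition of an unhindered phenol to an isocyanate (carbamoylation) is clean; the secondary carbamate is chosen because it can later be removed by mild amine treatment that an ortho-silyl group survives.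

Step 2
Reactants: 2 3,5-bis(benzyloxy)phenyl N-isopropylcarbamate
Product: 5 3,5-bis(benzyloxy)-2-(trimethylsilyl)phenyl N-isopropylcarbamate, via N-silyl carbamate 3 (not isolated), via C-silylated N-silyl carbamate 4 (not isolated)
Conditions: TMSOTf, TMEDA, Et2O, 0 °C to rt; then n-BuLi, TMEDA, −78 °C; then TMSCl, −78 °C to rt; aq. NH4Cl
Reagents that add atoms: chlorotrimethylsilane, C[Si](C)(C)Cl; trimethylsilyl trifluoromethanesulfonate, C[Si](C)(C)OS(=O)(=O)C(F)(F)F (its silyl group stays only in intermediates 3 and 4)
Why: Directed ortho-metalation: in situ N-silylation masks the N–H, the O-carbamate then directs n-BuLi/TMEDA to C2, which lies between the carbamate and a benzyloxy group and is equivalent to C6 by symmetry, and TMSCl traps the aryllithium; the N–Si bond is hydrolysed on neutral aqueous work-up.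

Step 3
Reactants: 5 3,5-bis(benzyloxy)-2-(trimethylsilyl)phenyl N-isopropylcarbamate
Product: 7 3,5-bis(benzyloxy)-2-(trimethylsilyl)phenyl trifluoromethanesulfonate, via silylphenol 6 (not isolated)
Conditions: Et2NH, DBU, MeCN, 40 °C; then PhNTf2, rt
Reagents that add atoms: N-phenylbis(trifluoromethanesulfonimide), O=S(=O)(N(c1ccccc1)S(=O)(=O)C(F)(F)F)C(F)(F)F
Why: DBU-promoted E1cB loss of isopropyl isocyanate from the secondary carbamate (trapped by Et2NH as a urea) frees the phenoxide, which PhNTf2 sulfonylates in the same flask; this carbamate-to-triflate exchange is the standard entry to 2-silylaryl triflates and avoids acid that could protodesilylate the electron-rich arene.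

Step 4
Reactants: 7 3,5-bis(benzyloxy)-2-(trimethylsilyl)phenyl trifluoromethanesulfonate; 8 1-heptyne; 9 carbon dioxide
Product: 12 6,8-bis(benzyloxy)-3-pentylisocoumarin, via aryne 10 (not isolated), via alkynylbenzoate 11 (not isolated)
Conditions: chloro[1,3-bis(2,6-diisopropylphenyl)imidazol-2-ylidene]copper (IPrCuCl, 10 mol %), CsF, Cs2CO3 (20 mol %), CO2 (1 atm), MeCN, 50 °C
Reagents that add atoms: none
Why: Fluoride attacks silicon of 7 and triflate leaves, giving 3,5-bis(benzyloxy)benzyne 10; the copper acetylide formed from 8 and IPrCuCl (monovalent copper) adds across the strained triple bond, placing the alkynyl carbon on the future C4a and copper on the future C8a. The arylcopper inserts CO2 (9) to give the copper-bound carboxylate 11 (C8a–C1), and the same NHC–copper centre activates the alkyne for anti attack of the carboxylate oxygen on the pentyl-bearing carbon, a 6-endo-dig closure that forms O2–C3 and the lactone ring; protonation of the vinylcopper by further 8 regenerates the acetylide. The closest known reaction type is the NHC–copper-catalysed three-component coupling of silylaryl triflates, terminal alkynes and CO2 to 3-substituted isocoumarins, in which 3-alkoxyarynes are accepted. No stereocentre is created. Three selectivities are needed: the acetylide must attack the aryne carbon meta to the adjacent benzyloxy group, which that oxygen secures by distorting the aryne and stabilising the carbon–copper bond developing next to it (the remote benzyloxy group exerts only a weak opposing bias); the arylcopper must take up CO2 faster than a proton, which the CO2 atmosphere, the aprotic medium and slow aryne release by sparingly soluble CsF favour; and closure must be 6-endo and not 5-exo to the alkylidene phthalide, for which the bulky carbene ligand on copper is the established control element. Because 7 derives from a symmetrical phenol only one aryne can form, and both benzyl ethers are inert to fluoride and to the copper species.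

Step 5
Reactants: 12 6,8-bis(benzyloxy)-3-pentylisocoumarin
Product: 13 6-(benzyloxy)-8-hydroxy-3-pentylisocoumarin
Conditions: MgBr2·OEt2, toluene–Et2O, 80 °C; aq. HCl work-up
Reagents that add atoms: none
Why: Chelation-controlled ether cleavage: magnesium bridges the lactone carbonyl oxygen and the peri C8 ether oxygen, so bromide removes only that benzyl group as benzyl bromide while the unchelated C6 benzyl ether stays.

Step 6
Reactants: 13 6-(benzyloxy)-8-hydroxy-3-pentylisocoumarin
Product: 14 6-(benzyloxy)-1-oxo-3-pentyl-1H-isochromen-8-yl trifluoromethanesulfonate
Conditions: Tf2O, pyridine, CH2Cl2, 0 °C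
Reagents that add atoms: trifluoromethanesulfonic anhydride, O=S(=O)(OS(=O)(=O)C(F)(F)F)C(F)(F)F
Why: O-sulfonylation of a hydrogen-bonded phenol with Tf2O and pyridine is routine for salicylate-type and peri-hydroxy carbonyl compounds; it turns the C8 oxygen into a leaving group on an electron-poor carbon.

Step 7
Reactants: 15 olivetol (5-pentylbenzene-1,3-diol)
Product: 17 2,4-dihydroxy-6-pentylbenzaldehyde, via iminium ion 16 (not isolated)
Conditions: POCl3, DMF, 0 °C to rt; then H2O, 50 °C
Reagents that add atoms: N,N-dimethylformamide, CN(C)C=O; water, O
Why: Vilsmeier–Haack formylation of a 5-alkylresorcinol takes place para to one hydroxyl and ortho to the other, at the carbon next to the alkyl chain; hydrolysis of the iminium ion gives the aldehyde.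

Step 8
Reactants: 17 2,4-dihydroxy-6-pentylbenzaldehyde
Product: 18 2-hydroxy-4-methoxy-6-pentylbenzaldehyde
Conditions: MeI (1.05 equiv), K2CO3, acetone, rt
Reagents that add atoms: iodomethane, CI
Why: Williamson etherification distinguishes the two phenols because the 2-hydroxyl is hydrogen-bonded to the formyl group and less nucleophilic, so one equivalent of MeI alkylates the para hydroxyl.

Step 9
Reactants: 18 2-hydroxy-4-methoxy-6-pentylbenzaldehyde
Product: 19 2-(benzyloxy)-4-methoxy-6-pentylbenzaldehyde
Conditions: BnBr, K2CO3, DMF, 60 °C
Reagents that add atoms: benzyl bromide, BrCc1ccccc1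
Why: Williamson benzylation of the remaining chelated phenol needs only a more polar solvent and warming; it masks the future C2' hydroxyl with the same group used on ring A.

Step 10
Reactants: 19 2-(benzyloxy)-4-methoxy-6-pentylbenzaldehyde
Product: 21 2-(benzyloxy)-4-methoxy-6-pentylphenol, via aryl formate 20 (not isolated)
Conditions: mCPBA, CH2Cl2, 0 °C to rt; then K2CO3 (cat.), MeOH, rt
Reagents that add atoms: 3-chloroperoxybenzoic acid, OOC(=O)c1cccc(Cl)c1
Why: Dakin-type Baeyer–Villiger oxidation: in the Criegee intermediate the electron-rich aryl group migrates in preference to hydride, giving the aryl formate, which is methanolysed in the same flask to the phenol.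

Step 11
Reactants: 14 6-(benzyloxy)-1-oxo-3-pentyl-1H-isochromen-8-yl trifluoromethanesulfonate; 21 2-(benzyloxy)-4-methoxy-6-pentylphenol
Product: 22 6-(benzyloxy)-8-[2-(benzyloxy)-4-methoxy-6-pentylphenoxy]-3-pentylisocoumarin
Conditions: Pd(OAc)2 (5 mol %), 2-di-tert-butylphosphino-2',4',6'-triisopropylbiphenyl (7.5 mol %), K3PO4, toluene, 100 °C
Reagents that add atoms: none
Why: Palladium-catalysed C–O cross-coupling of an aryl triflate with a phenol (Buchwald–Hartwig-type diaryl ether synthesis): zerovalent palladium formed in situ inserts readily into the electron-poor C8–OTf bond, and the bulky di-tert-butylbiarylphosphine forces C–O reductive elimination, which is favoured by the electron-poor aryl group on palladium and the electron-rich phenoxide; sparingly soluble K3PO4 in toluene limits S–O cleavage of the triflate and leaves the lactone closed.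

Step 12
Reactants: 22 6-(benzyloxy)-8-[2-(benzyloxy)-4-methoxy-6-pentylphenoxy]-3-pentylisocoumarin
Product: 23 6-hydroxy-8-(2-hydroxy-4-methoxy-6-pentylphenoxy)-3-pentylisocoumarin
Conditions: BCl3, pentamethylbenzene, CH2Cl2, −78 °C; then MeOH, aq. work-up
Reagents that add atoms: none
Why: Lewis-acid debenzylation with BCl3 and pentamethylbenzene as a non-basic benzyl cation scavenger cleaves both aryl benzyl ethers at low temperature; the aryl methyl ether, the diaryl ether, the lactone and the C3–C4 double bond should be untouched, and the scavenger prevents Friedel–Crafts benzylation of ring B.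

## Compound list

1 | 3,5-bis(benzyloxy)phenol | Oc1cc(OCc2ccccc2)cc(OCc2ccccc2)c1 | starting material
2 | 3,5-bis(benzyloxy)phenyl N-isopropylcarbamate | CC(C)NC(=O)Oc1cc(OCc2ccccc2)cc(OCc2ccccc2)c1 | intermediate
3 | 3,5-bis(benzyloxy)phenyl N-isopropyl-N-(trimethylsilyl)carbamate | CC(C)N([Si](C)(C)C)C(=O)Oc1cc(OCc2ccccc2)cc(OCc2ccccc2)c1 | intermediate (not isolated)
4 | 3,5-bis(benzyloxy)-2-(trimethylsilyl)phenyl N-isopropyl-N-(trimethylsilyl)carbamate | CC(C)N([Si](C)(C)C)C(=O)Oc1cc(OCc2ccccc2)cc(OCc2ccccc2)c1[Si](C)(C)C | intermediate (not isolated)
5 | 3,5-bis(benzyloxy)-2-(trimethylsilyl)phenyl N-isopropylcarbamate | CC(C)NC(=O)Oc1cc(OCc2ccccc2)cc(OCc2ccccc2)c1[Si](C)(C)C | intermediate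
6 | 3,5-bis(benzyloxy)-2-(trimethylsilyl)phenol (present as its phenoxide) | Oc1cc(OCc2ccccc2)cc(OCc2ccccc2)c1[Si](C)(C)C | intermediate (not isolated)
7 | 3,5-bis(benzyloxy)-2-(trimethylsilyl)phenyl trifluoromethanesulfonate | C[Si](C)(C)c1c(OCc2ccccc2)cc(OCc2ccccc2)cc1OS(=O)(=O)C(F)(F)F | intermediate
8 | 1-heptyne | CCCCCC#C | starting material
9 | carbon dioxide | O=C=O | starting material
10 | 3,5-bis(benzyloxy)benzyne (3,5-bis(benzyloxy)-1,2-didehydrobenzene) | C1#CC(OCc2ccccc2)=CC(OCc2ccccc2)=C1 | intermediate (not isolated)
11 | 2,4-bis(benzyloxy)-6-(hept-1-yn-1-yl)benzoate (carboxylate bound to the copper catalyst) | CCCCCC#Cc1cc(OCc2ccccc2)cc(OCc2ccccc2)c1C(=O)[O-] | intermediate (not isolated)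
12 | 6,8-bis(benzyloxy)-3-pentylisocoumarin (6,8-bis(benzyloxy)-3-pentyl-1H-isochromen-1-one) | CCCCCc1cc2cc(OCc3ccccc3)cc(OCc3ccccc3)c2c(=O)o1 | intermediate
13 | 6-(benzyloxy)-8-hydroxy-3-pentylisocoumarin | CCCCCc1cc2cc(OCc3ccccc3)cc(O)c2c(=O)o1 | intermediate
14 | 6-(benzyloxy)-1-oxo-3-pentyl-1H-isochromen-8-yl trifluoromethanesulfonate | CCCCCc1cc2cc(OCc3ccccc3)cc(OS(=O)(=O)C(F)(F)F)c2c(=O)o1 | intermediate
15 | olivetol (5-pentylbenzene-1,3-diol) | CCCCCc1cc(O)cc(O)c1 | starting material
16 | [(2,4-dihydroxy-6-pentylphenyl)methylidene]dimethyliminium ion | CCCCCc1cc(O)cc(O)c1C=[N+](C)C | intermediate (not isolated)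
17 | 2,4-dihydroxy-6-pentylbenzaldehyde | CCCCCc1cc(O)cc(O)c1C=O | intermediate
18 | 2-hydroxy-4-methoxy-6-pentylbenzaldehyde | CCCCCc1cc(OC)cc(O)c1C=O | intermediate
19 | 2-(benzyloxy)-4-methoxy-6-pentylbenzaldehyde | CCCCCc1cc(OC)cc(OCc2ccccc2)c1C=O | intermediate
20 | 2-(benzyloxy)-4-methoxy-6-pentylphenyl formate | CCCCCc1cc(OC)cc(OCc2ccccc2)c1OC=O | intermediate (not isolated)
21 | 2-(benzyloxy)-4-methoxy-6-pentylphenol | CCCCCc1cc(OC)cc(OCc2ccccc2)c1O | intermediate
22 | 6-(benzyloxy)-8-[2-(benzyloxy)-4-methoxy-6-pentylphenoxy]-3-pentylisocoumarin | CCCCCc1cc2cc(OCc3ccccc3)cc(Oc3c(OCc4ccccc4)cc(OC)cc3CCCCC)c2c(=O)o1 | intermediate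
23 | 6-hydroxy-8-(2-hydroxy-4-methoxy-6-pentylphenoxy)-3-pentylisocoumarin (6-hydroxy-8-(2-hydroxy-4-methoxy-6-pentylphenoxy)-3-pentyl-1H-isochromen-1-one) | CCCCCc1cc2cc(O)cc(Oc3c(O)cc(OC)cc3CCCCC)c2c(=O)o1 | target

## Step count and risk

Total: 12 steps. Longest linear sequence: 8 steps (steps 1 to 6, 11 and 12); the ring B branch (steps 7 to 10) has 4 steps.

**Step 4 (key step).**
- What may go wrong: the arylcopper may be protonated before it inserts CO2, giving plain hydroalkynylation. The copper acetylide may be carboxylated before it meets the aryne. The carboxylate may close 5-exo to the alkylidene phthalide. The doubly alkoxylated aryne is less electrophilic and may be consumed by the carboxylate product or by oligomerisation.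
- Fallback: set out from 7 and return at 12 by a stepwise aryne route that keeps the same polarisation. Fluoride-induced insertion of the aryne into a C–C bond of dimethyl malonate should give methyl 2,4-bis(benzyloxy)-6-(2-methoxy-2-oxoethyl)benzoate F1, with the ester on the carbon next to the benzyloxy group. Saponification gives 2,4-bis(benzyloxy)-6-(carboxymethyl)benzoic acid F2 and dehydration gives 6,8-bis(benzyloxy)isochromane-1,3-dione F3. C-Acylation of F3 with hexanoyl chloride and an amine base, then acid-promoted ring opening, decarboxylation and relactonisation, is the classical homophthalic anhydride route to 3-alkylisocoumarins and delivers 12.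

**Step 11.**
- What may go wrong: the phenoxide may attack sulfur of the triflate (triflyl transfer back to 13). Reductive elimination with the 2,6-disubstituted phenoxide may be slow, so that reduction of the triflate competes.
- Fallback: set out from 14 and return at 22 by an oxidative copper coupling. Miyaura borylation of 14 (bis(pinacolato)diboron, PdCl2(dppf), KOAc, dioxane) gives 6-(benzyloxy)-3-pentyl-8-(4,4,5,5-tetramethyl-1,3,2-dioxaborolan-2-yl)isocoumarin F4. Chan–Lam coupling of F4 with phenol 21 (Cu(OAc)2, divalent copper, pyridine, air, molecular sieves) then gives 22. Hindered ortho-disubstituted phenols are accepted as the nucleophile in this coupling.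

**Step 2.**
- What may go wrong: metalation may occur at a benzylic CH2 (followed by Wittig rearrangement) or at C4 between the two benzyloxy groups. The very electron-rich aryl silane may lose silicon by protodesilylation during work-up.
- Fallback: set out from 1 and return at 7 without any C–H deprotonation. Ortho-bromination of 1 (NBS, CH2Cl2, low temperature, secondary amine catalyst) gives 3,5-bis(benzyloxy)-2-bromophenol F5. O-Silylation with hexamethyldisilazane gives [3,5-bis(benzyloxy)-2-bromophenoxy]trimethylsilane F6. Bromine–lithium exchange with n-BuLi at −78 °C then triggers the retro-Brook shift of silicon from oxygen to carbon, and the resulting lithium phenoxide of 6 is trapped with Tf2O to give 7.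

**Step 12.**
- What may go wrong: BCl3 may also cleave the C4' methyl ether if the mixture warms. Ring B may be C-benzylated if cation scavenging is too slow.
- Fallback: set out from 22 and return at 23 by hydrogenolysis (H2, palladium on carbon, EtOAc, stopped after two equivalents of hydrogen so that the C3–C4 double bond is spared). This fallback makes no new compound (F0).

**Step 5.**
- What may go wrong: discrimination between the two benzyl ethers may be incomplete, or cleavage at the usable temperature may be slow.
- Fallback: set out from 12 and return at 13 in two steps. Hydrogenolysis of both benzyl ethers (H2, palladium on carbon, EtOAc) gives 6,8-dihydroxy-3-pentylisocoumarin F7. Benzylation with one equivalent of BnBr and K2CO3 in acetone then takes place at the non-chelated 6-hydroxyl and gives 13.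

## Further compounds

F1 | step 4 | methyl 2,4-bis(benzyloxy)-6-(2-methoxy-2-oxoethyl)benzoate | COC(=O)Cc1cc(OCc2ccccc2)cc(OCc2ccccc2)c1C(=O)OC
F2 | step 4 | 2,4-bis(benzyloxy)-6-(carboxymethyl)benzoic acid | OC(=O)Cc1cc(OCc2ccccc2)cc(OCc2ccccc2)c1C(=O)O
F3 | step 4 | 6,8-bis(benzyloxy)isochromane-1,3-dione | O=C1Cc2cc(OCc3ccccc3)cc(OCc3ccccc3)c2C(=O)O1
F4 | step 11 | 6-(benzyloxy)-3-pentyl-8-(4,4,5,5-tetramethyl-1,3,2-dioxaborolan-2-yl)isocoumarin | CCCCCc1cc2cc(OCc3ccccc3)cc(B3OC(C)(C)C(C)(C)O3)c2c(=O)o1
F5 | step 2 | 3,5-bis(benzyloxy)-2-bromophenol | Oc1cc(OCc2ccccc2)cc(OCc2ccccc2)c1Br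
F6 | step 2 | [3,5-bis(benzyloxy)-2-bromophenoxy]trimethylsilane | C[Si](C)(C)Oc1cc(OCc2ccccc2)cc(OCc2ccccc2)c1Br
F0 | step 12 | none | none
F7 | step 5 | 6,8-dihydroxy-3-pentylisocoumarin | CCCCCc1cc2cc(O)cc(O)c2c(=O)o1
A1 | alternative 1 | methyl 2-(2-benzyloxy-4-methoxy-6-pentylphenoxy)-6-methyl-4-(triisopropylsilyloxy)benzoate | COC(=O)c1c(C)cc(O[Si](C(C)C)(C(C)C)C(C)C)cc1Oc1c(OCc2ccccc2)cc(OC)cc1CCCCC
A2 | alternative 1 | methyl 4-(2-benzyloxy-4-methoxy-6-pentylphenoxy)-6-methyl-2-oxo-2H-pyran-5-carboxylate | COC(=O)c1c(C)oc(=O)cc1Oc1c(OCc2ccccc2)cc(OC)cc1CCCCC
A3 | alternative 1 | (triisopropylsilyloxy)ethyne | C#CO[Si](C(C)C)(C(C)C)C(C)C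
A4 | alternative 2 | methyl 1-[5-(benzyloxy)-2-(diethylcarbamoyl)-3-methylphenoxy]-2,4-dioxo-6-pentylcyclohexane-1-carboxylate (diastereomer mixture) | CCCCCC1CC(=O)CC(=O)C1(Oc1cc(OCc2ccccc2)cc(C)c1C(=O)N(CC)CC)C(=O)OC
A5 | alternative 2 | dimethyl 2-[5-(benzyloxy)-2-(diethylcarbamoyl)-3-methylphenoxy]malonate | COC(=O)C(Oc1cc(OCc2ccccc2)cc(C)c1C(=O)N(CC)CC)C(=O)OC
A6 | alternative 2 | (E)-non-3-en-2-one | CCCCC/C=C/C(C)=O
A7 | alternative 3 | methyl 2-(2-benzyloxy-4-methoxy-6-pentylphenoxy)-4-hydroxy-6-methylbenzoate | COC(=O)c1c(C)cc(O)cc1Oc1c(OCc2ccccc2)cc(OC)cc1CCCCC
A8 | alternative 3 | methyl 2-diazo-4-methyl-3-oxopent-4-enoate | COC(=O)C(=[N+]=[N-])C(=O)C(C)=C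
A9 | alternative 3 | 1-(benzyloxy)-2-(ethynyloxy)-5-methoxy-3-pentylbenzene | C#COc1c(OCc2ccccc2)cc(OC)cc1CCCCC
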